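**Plan**
- Common core: cis-fused 3,7-dioxabicyclo[3.3.0]octan-1-ol, (7S,8R,7'R,8'S), with two exo 4-hydroxy-3-methoxyphenyl groups. Ring A sits on C7 (next to C8–H) and ring B on C7' (next to C8'–O).
- Differences: H or OMe at C5 of ring A, H or OMe at C5' of ring B, OH or OAc at C8'.
- Shared intermediate 19 is 8-hydroxypinoresinol with Br at C5, I at C5' and the C8'–OH free. Each C–X can become C–H or C–OMe, I reacts before Br, and OH can become OAc.
- Enabling feature: each ring oxygen bridges a CH2 (C9', C9) and a benzylic CH (C7, C7') that lies para to a phenol OH. Both ring C–O bonds are therefore 1,6-adducts of a primary alcohol to a p-quinone methide, and the halogens block the only free ortho positions.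
- Retrosynthesis: cut O–C7 and O–C7' together (both rings, both benzylic stereocentres) to reach the open-chain triol 17, which holds only C8 and C8'. Then cut C8'–C7' and C8–C7 to reach (S)-malate (C9'–C8'(OH)–C8–C9) and two benzyl bromides made from 5-iodo- and 5-bromovanillin.
- Ring order: no ring exists before step 13. There ring 1 (C7–O–C9'–C8'–C8) and ring 2 (C7'–O–C9–C8–C8') form in one operation.

Key step: step 13
Shared intermediate: compound 19

Remark: lignan numbering is used. Unprimed atoms belong to the half whose C8 bears H (ring A), primed atoms to the half whose C8' bears oxygen (ring B). Compounds 1, 5 and 9 are taken as commercial.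

**Trunk**

Step 1
Reactants: 1 5-bromovanillin
Product: 2 4-(benzyloxy)-3-bromo-5-methoxybenzaldehyde
Conditions: BnBr, K2CO3, DMF, 60 °C
Reagents that add atoms: benzyl bromide, BrCc1ccccc1
Why: Williamson ether synthesis on the acidic phenol; the benzyl ether should survive LDA, KOH, acid acetalisation and hydride, and it can later be removed without reducing C–Br.

Step 2
Reactants: 2 4-(benzyloxy)-3-bromo-5-methoxybenzaldehyde
Product: 3 [4-(benzyloxy)-3-bromo-5-methoxyphenyl]methanol
Conditions: NaBH4, THF/MeOH, 0 °C
Reagents that add atoms: none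
Why: Borohydride reduction of an aldehyde, to which the aryl bromide and the benzyl ether are inert.

Step 3
Reactants: 3 [4-(benzyloxy)-3-bromo-5-methoxyphenyl]methanol
Product: 4 2-(benzyloxy)-1-bromo-5-(bromomethyl)-3-methoxybenzene (ring-A benzyl bromide)
Conditions: PBr3, CH2Cl2, 0 °C
Reagents that add atoms: phosphorus tribromide, BrP(Br)Br
Why: Bromination of a benzylic alcohol through its phosphite ester (SN2) under conditions that leave the aryl ethers alone.

Step 4
Reactants: 5 5-iodovanillin
Product: 6 4-(benzyloxy)-3-iodo-5-methoxybenzaldehyde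
Conditions: BnBr, K2CO3, DMF, 60 °C
Reagents that add atoms: benzyl bromide, BrCc1ccccc1
Why: Williamson ether synthesis, as in step 1.

Step 5
Reactants: 6 4-(benzyloxy)-3-iodo-5-methoxybenzaldehyde
Product: 7 [4-(benzyloxy)-3-iodo-5-methoxyphenyl]methanol
Conditions: NaBH4, THF/MeOH, 0 °C
Reagents that add atoms: none
Why: Borohydride reduction of the aldehyde, which does not touch the aryl iodide.

Step 6
Reactants: 7 [4-(benzyloxy)-3-iodo-5-methoxyphenyl]methanol
Product: 8 2-(benzyloxy)-5-(bromomethyl)-1-iodo-3-methoxybenzene (ring-B benzyl bromide)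
Conditions: PBr3, CH2Cl2, 0 °C
Reagents that add atoms: phosphorus tribromide, BrP(Br)Br
Why: Bromination of the benzylic alcohol through its phosphite ester, as in step 3.

Step 7
Reactants: 9 diisopropyl (S)-malate; 4 ring-A benzyl bromide
Product: 11 diisopropyl (2S,3R)-3-[4-(benzyloxy)-3-bromo-5-methoxybenzyl]-2-hydroxysuccinate, via dilithium alkoxide–enolate of diisopropyl malate 10 (not isolated)
Conditions: LDA (2.2 equiv), THF, −78 to −20 °C; then 4, −78 to −10 °C; AcOH
Reagents that add atoms: none
Why: Fráter–Seebach alkylation, in which the lithium-chelated alkoxide–enolate 10 is attacked on the face opposite the ester group of the carbinol carbon, so C8 is set anti to the C8' oxygen (3R) and the C8–C7 bond is made.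

Step 8
Reactants: 11 diisopropyl (2S,3R)-3-[4-(benzyloxy)-3-bromo-5-methoxybenzyl]-2-hydroxysuccinate
Product: 12 (2S,3R)-3-[4-(benzyloxy)-3-bromo-5-methoxybenzyl]-2-hydroxysuccinic acid
Conditions: KOH, THF/H2O, 60 °C; then aq HCl
Reagents that add atoms: potassium hydroxide, [K+].[OH-]
Why: Saponification; once the carboxylate has formed, C8–H is too weakly acidic to epimerise, and the benzyl ether and aryl bromide are stable to base.

Step 9
Reactants: 12 (2S,3R)-3-[4-(benzyloxy)-3-bromo-5-methoxybenzyl]-2-hydroxysuccinic acid
Product: 13 (2R)-3-[4-(benzyloxy)-3-bromo-5-methoxyphenyl]-2-[(2S,4S)-2-tert-butyl-5-oxo-1,3-dioxolan-4-yl]propanoic acid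
Conditions: t-BuCHO, p-TsOH (cat.), H2SO4 (cat.), pentane/CH2Cl2, reflux, water separator
Reagents that add atoms: pivalaldehyde, CC(C)(C)C=O
Why: Acid-catalysed acetalisation of the α-hydroxy acid (first stage of self-regeneration of stereocentres), where the five-membered dioxolanone is preferred to the six-membered alternative and the cis isomer is favoured, so the new acetal centre (2S) stores the C8' information.

Step 10
Reactants: 13 the dioxolanone acid; 8 ring-B benzyl bromide
Product: 15 (2R)-3-[4-(benzyloxy)-3-bromo-5-methoxyphenyl]-2-[(2S,4S)-4-[4-(benzyloxy)-3-iodo-5-methoxybenzyl]-2-tert-butyl-5-oxo-1,3-dioxolan-4-yl]propanoic acid, via dilithium carboxylate–enolate of 13 14 (not isolated)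
Conditions: LiHMDS (2.3 equiv), THF, −78 °C; then 8, −78 to −30 °C; aq HCl
Reagents that add atoms: none
Why: Enolate alkylation with self-regeneration of the stereocentre, in which the planar enolate 14 is attacked anti to the tert-butyl group, so the benzyl group takes the place of H with overall retention and quaternary C8' (S) and the C8'–C7' bond are set.

Step 11
Reactants: 15 the dialkylated dioxolanone acid
Product: 16 (2S,3S)-3-[4-(benzyloxy)-3-bromo-5-methoxybenzyl]-2-[4-(benzyloxy)-3-iodo-5-methoxybenzyl]butane-1,2,4-triol
Conditions: LiAlH4, THF, 0 °C; aqueous work-up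
Reagents that add atoms: none
Why: Hydride reduction of the acid and of the acylal-type lactone, whose hemiacetal collapses, turns C9 and C9' into CH2OH and frees the C8'–OH; 0 °C and a short contact time should keep C–I and C–Br intact.

Step 12
Reactants: 16 the bis(benzyl ether) triol
Product: 17 (2S,3S)-3-(3-bromo-4-hydroxy-5-methoxybenzyl)-2-(4-hydroxy-3-iodo-5-methoxybenzyl)butane-1,2,4-triol
Conditions: BCl3, pentamethylbenzene, CH2Cl2, −78 °C; then MeOH, H2O
Reagents that add atoms: none
Why: Lewis-acid cleavage of aryl benzyl ethers with a non-basic cation scavenger is non-reductive, so both halogens stay, and at −78 °C the aryl methyl ethers and the unactivated tertiary alcohol should stay as well.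

Step 13
Reactants: 17 the bisphenol triol
Product: 19 (7S,8R,7'R,8'S)-5-bromo-5'-iodo-8-hydroxypinoresinol, via bis(p-quinone methide) 18 (not isolated)
Conditions: Ag2O (2.5 equiv), CH2Cl2/acetone, rt, dark
Reagents that add atoms: none
Why: Ag2O takes each 2,6-disubstituted phenol to its phenoxyl radical, disproportionation gives the two p-quinone methides of 18, and each is captured by the primary hydroxyl four atoms away, so two benzylic C–H bonds become the two ring C–O bonds and rearomatisation drives both closures (the two events may also run one after the other). The closest known reaction types are the Ag2O or DDQ dehydrogenation of 4-alkyl-2,6-disubstituted phenols to quinone methides with 1,6-addition of alcohols, the radical-induced closure of dibenzylbutanediol lignans to 7,9'-epoxylignans, and the spontaneous double closure of the bis-quinone methide formed on oxidative 8–8' coupling of coniferyl-type alcohols. Ring 1 closes by 5-exo-trig attack of O9' on C7 and ring 2 by 5-exo-trig attack of O9 on C7', and the cis fusion follows from the fixed C8/C8' configuration, which holds C7 and C9' on one side and C9 and C7' on one side. C7 is controlled by allylic 1,3-strain, with C8–H in the plane of the quinone methide and O9' arriving from the side of its own tether C8', so ring A ends cis to H8 (exo, 7S); C7' is controlled the same way with the small C8'–OH in the plane, so ring B ends cis to that OH (exo, 7'R). The step needs selectivity among three hydroxyls and among radical pathways: every other O-to-C7 or O-to-C7' closure would give a three- or four-membered ring, no benzylic hydroxyl is present that could form a 7,7'-epoxide, Br and I occupy the only free ortho positions and suppress C5 coupling, and quaternary C8' rules out tautomerisation of the C7' quinone methide. The C7 quinone methide could still tautomerise to a styrene, which is why a neutral aprotic medium and an intramolecular trap are chosen.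

**Branch to 8-hydroxypinoresinol (compound 20)**

Step 14
Reactants: 19 5-bromo-5'-iodo-8-hydroxypinoresinol
Product: 20 8-hydroxypinoresinol
Conditions: H2 (1 atm), Pd/C, Et3N, MeOH, rt
Reagents that add atoms: none
Why: Catalytic hydrodehalogenation, in which the aryl C–I and C–Br bonds add to Pd far faster than the benzylic C–O bonds of the furofuran are hydrogenolysed, and Et3N traps HX so that no acid can ionise C7–O or C7'–O.

**Branch to 1-Acetoxypinoresinol (compound 22)**

Step 15
Reactants: 20 8-hydroxypinoresinol
Product: 21 8-hydroxypinoresinol triacetate (4-O, 4'-O and 8'-O acetyl)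
Conditions: Ac2O, DMAP (cat.), pyridine, 40 °C
Reagents that add atoms: acetic anhydride, CC(=O)OC(C)=O
Why: DMAP-catalysed acylation; all three hydroxyls are meant to react, so no site selectivity is needed, and the acylpyridinium ion is active enough for the tertiary bridgehead alcohol.

Step 16
Reactants: 21 the triacetate
Product: 22 1-acetoxypinoresinol
Conditions: pyrrolidine (2.5 equiv), CH2Cl2, 0 °C to rt
Reagents that add atoms: none
Why: Aminolysis of aryl esters; the two aryl acetates have a phenoxide leaving group and an open carbonyl, whereas the tertiary bridgehead acetate has an alkoxide leaving group and a crowded carbonyl and should remain.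

**Branch to 8-Hydroxysyringaresinol (compound 23)**

Step 17
Reactants: 19 5-bromo-5'-iodo-8-hydroxypinoresinol
Product: 23 8-hydroxysyringaresinol
Conditions: NaOMe (excess), CuI (cat.), DMF/MeOH, 100 °C; AcOH
Reagents that add atoms: sodium methoxide, [Na+].[O-]C
Why: Ullmann-type copper-catalysed methoxylation of o-halophenoxides (the reaction type that turns 5-bromovanillin into syringaldehyde); both C–X bonds are meant to react, methoxide in large excess outcompetes the hindered phenoxides, and any reversible phenoxide-induced ring opening should re-close through the same quinone methide.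

**Branch to Fraxiresinol (compound 25)**

Step 18
Reactants: 19 5-bromo-5'-iodo-8-hydroxypinoresinol
Product: 24 5-bromofraxiresinol (ring A 3-bromo-4-hydroxy-5-methoxyphenyl, ring B syringyl)
Conditions: CuI (cat.), 3,4,7,8-tetramethyl-1,10-phenanthroline (cat.), Cs2CO3, MeOH/toluene, 75 °C; AcOH
Reagents that add atoms: methanol, CO
Why: Ligand-accelerated Ullmann etherification; the weaker C–I bond on ring B is activated by Cu(I) at a temperature at which the C–Br bond on ring A is inert, and that bond strength difference sets the C5' site apart.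

Step 19
Reactants: 24 5-bromofraxiresinol
Product: 25 fraxiresinol
Conditions: H2 (1 atm), Pd/C, Et3N, MeOH, rt
Reagents that add atoms: none
Why: Catalytic hydrodebromination; the single C–Br bond is cleaved faster than the benzylic ring C–O bonds, and Et3N keeps the medium free of acid.

**Compound list**

| No. | Name | SMILES | Role |
|---|---|---|---|
| 1 | 5-bromovanillin | O=Cc1cc(OC)c(O)c(Br)c1 | starting material |
| 2 | 4-(benzyloxy)-3-bromo-5-methoxybenzaldehyde | O=Cc1cc(OC)c(OCc2ccccc2)c(Br)c1 | intermediate |
| 3 | [4-(benzyloxy)-3-bromo-5-methoxyphenyl]methanol | OCc1cc(OC)c(OCc2ccccc2)c(Br)c1 | intermediate |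
| 4 | ring-A benzyl bromide | BrCc1cc(OC)c(OCc2ccccc2)c(Br)c1 | intermediate |
| 5 | 5-iodovanillin | O=Cc1cc(OC)c(O)c(I)c1 | starting material |
| 6 | 4-(benzyloxy)-3-iodo-5-methoxybenzaldehyde | O=Cc1cc(OC)c(OCc2ccccc2)c(I)c1 | intermediate |
| 7 | [4-(benzyloxy)-3-iodo-5-methoxyphenyl]methanol | OCc1cc(OC)c(OCc2ccccc2)c(I)c1 | intermediate |
| 8 | ring-B benzyl bromide | BrCc1cc(OC)c(OCc2ccccc2)c(I)c1 | intermediate |
| 9 | diisopropyl (S)-malate | CC(C)OC(=O)C[C@H](O)C(=O)OC(C)C | starting material |
| 10 | dilithium alkoxide–enolate of 9 | CC(C)OC(=O)[C@@H]([O-])C=C([O-])OC(C)C.[Li+].[Li+] | intermediate |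
| 11 | diisopropyl (2S,3R)-3-(arylmethyl)-2-hydroxysuccinate | CC(C)OC(=O)[C@@H](O)[C@@H](Cc1cc(OC)c(OCc2ccccc2)c(Br)c1)C(=O)OC(C)C | intermediate |
| 12 | (2S,3R)-3-(arylmethyl)-2-hydroxysuccinic acid | OC(=O)[C@@H](O)[C@@H](Cc1cc(OC)c(OCc2ccccc2)c(Br)c1)C(=O)O | intermediate |
| 13 | cis-(2S,4S)-dioxolanone acid | O=C1O[C@@H](C(C)(C)C)O[C@H]1[C@@H](Cc2cc(OC)c(OCc3ccccc3)c(Br)c2)C(=O)O | intermediate |
| 14 | dilithium carboxylate–enolate of 13 | CC(C)(C)[C@@H]1OC([O-])=C(O1)[C@@H](Cc2cc(OC)c(OCc3ccccc3)c(Br)c2)C([O-])=O.[Li+].[Li+] | intermediate |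
| 15 | dialkylated dioxolanone acid | O=C1O[C@@H](C(C)(C)C)O[C@@]1(Cc2cc(OC)c(OCc3ccccc3)c(I)c2)[C@@H](Cc2cc(OC)c(OCc3ccccc3)c(Br)c2)C(=O)O | intermediate |
| 16 | (2S,3S)-bis(benzyl ether) triol | OC[C@](O)(Cc1cc(OC)c(OCc2ccccc2)c(I)c1)[C@H](CO)Cc1cc(OC)c(OCc2ccccc2)c(Br)c1 | intermediate |
| 17 | (2S,3S)-bisphenol triol | OC[C@](O)(Cc1cc(OC)c(O)c(I)c1)[C@H](CO)Cc1cc(OC)c(O)c(Br)c1 | intermediate |
| 18 | bis(p-quinone methide) | OC[C@](O)(C=C1C=C(OC)C(=O)C(I)=C1)[C@H](CO)C=C1C=C(OC)C(=O)C(Br)=C1 | intermediate |
| 19 | 5-bromo-5'-iodo-8-hydroxypinoresinol | COc1cc([C@H]2OC[C@]3(O)[C@@H](c4cc(OC)c(O)c(I)c4)OC[C@H]23)cc(Br)c1O | intermediate |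
| 20 | 8-hydroxypinoresinol | COc1cc([C@H]2OC[C@]3(O)[C@@H](c4ccc(O)c(OC)c4)OC[C@H]23)ccc1O | target |
| 21 | 8-hydroxypinoresinol triacetate | COc1cc([C@H]2OC[C@]3(OC(C)=O)[C@@H](c4ccc(OC(C)=O)c(OC)c4)OC[C@H]23)ccc1OC(C)=O | intermediate |
| 22 | 1-Acetoxypinoresinol | COc1cc([C@H]2OC[C@]3(OC(C)=O)[C@@H](c4ccc(O)c(OC)c4)OC[C@H]23)ccc1O | target |
| 23 | 8-Hydroxysyringaresinol | COc1cc([C@H]2OC[C@]3(O)[C@@H](c4cc(OC)c(O)c(OC)c4)OC[C@H]23)cc(OC)c1O | target |
| 24 | 5-bromofraxiresinol | COc1cc([C@H]2OC[C@]3(O)[C@@H](c4cc(OC)c(O)c(OC)c4)OC[C@H]23)cc(Br)c1O | intermediate |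
| 25 | Fraxiresinol | COc1cc([C@H]2OC[C@]3(O)[C@@H](c4cc(OC)c(O)c(OC)c4)OC[C@H]23)ccc1O | target |

Totals for 1-Acetoxypinoresinol (compound 22): total step count 16, longest linear sequence 13
Totals for 8-hydroxypinoresinol (compound 20): total step count 14, longest linear sequence 11
Totals for 8-Hydroxysyringaresinol (compound 23): total step count 14, longest linear sequence 11
Totals for Fraxiresinol (compound 25): total step count 15, longest linear sequence 12

**Steps most likely to fail**

**Step 13.**
- What may go wrong: the C7 quinone methide may tautomerise to the styrene before it is trapped, the product phenols may be oxidised further, iodine may be lost by radical ipso substitution, or the facial selectivity of one closure may be poor.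
- Fallback: it sets out from 17, returns at 19, and replaces phenol oxidation by radical C–H bromination followed by 1,6-elimination.
- Ac2O in pyridine without DMAP acylates the two phenols and the two primary hydroxyls to give the (2S,3S)-tetraacetate F1.
- Wohl–Ziegler bromination (NBS, AIBN, PhCF3, reflux) of the now electron-poorer rings gives the 7,7'-dibromide F2 as a mixture of benzylic epimers.
- K2CO3 in MeOH/THF strips the four acetates. The phenoxides expel bromide and the same two quinone methides arise with no oxidant in the flask, to be closed by the freed primary hydroxyls.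
- Any solvent adduct is a p-hydroxybenzyl ether and should re-enter the quinone methide manifold with a trace of camphorsulfonic acid in CH2Cl2.

**Step 10.**
- What may go wrong: alkylation at the crowded enolate carbon may be sluggish, the enolate may fragment with loss of the acetal, or facial control may erode.
- Fallback: it sets out from 13, returns at 16, and replaces acetal control by 1,2-induction in a lactone.
- BH3·SMe2 reduces the free acid. A trace of p-TsOH then moves the acyl group onto the new primary hydroxyl to give (3S,4S)-4-[4-(benzyloxy)-3-bromo-5-methoxybenzyl]-3-hydroxydihydrofuran-2(3H)-one F3.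
- The alkoxide–enolate dianion of F3 (LDA, 2.2 equiv, THF, −78 °C) is alkylated by 8 anti to the C8 benzyl group, which gives the (3S,4S)-3,4-dibenzyl-3-hydroxylactone F4.
- LiAlH4 at 0 °C opens F4 to 16.

**Step 18.**
- What may go wrong: discrimination between C–I and C–Br may be incomplete, protodehalogenation may intervene, or the phenoxides may be O-arylated.
- Fallback: it sets out from 19, returns at 24, and moves the selectivity-determining event to palladium.
- Miyaura borylation (PdCl2(dppf), B2pin2, KOAc, dioxane, 80 °C) should occur only at C–I and give the 5'-pinacolboronate F5.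
- Chan–Lam coupling of F5 with methanol (Cu(OAc)2, DMAP, MeOH, air, molecular sieves) gives 24.

**Further compounds**
F1 | step 13 | (2S,3S)-tetraacetate of 17 (both phenols and both primary hydroxyls) | CC(=O)OC[C@](O)(Cc1cc(OC)c(OC(C)=O)c(I)c1)[C@H](COC(C)=O)Cc1cc(OC)c(OC(C)=O)c(Br)c1
F2 | step 13 | 7,7'-dibromide of F1 (benzylic epimers) | CC(=O)OC[C@](O)(C(Br)c1cc(OC)c(OC(C)=O)c(I)c1)[C@H](COC(C)=O)C(Br)c1cc(OC)c(OC(C)=O)c(Br)c1
F3 | step 10 | (3S,4S)-4-[4-(benzyloxy)-3-bromo-5-methoxybenzyl]-3-hydroxydihydrofuran-2(3H)-one | O=C1OC[C@H](Cc2cc(OC)c(OCc3ccccc3)c(Br)c2)[C@@H]1O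
F4 | step 10 | (3S,4S)-4-[4-(benzyloxy)-3-bromo-5-methoxybenzyl]-3-[4-(benzyloxy)-3-iodo-5-methoxybenzyl]-3-hydroxydihydrofuran-2(3H)-one | O=C1OC[C@H](Cc2cc(OC)c(OCc3ccccc3)c(Br)c2)[C@@]1(O)Cc2cc(OC)c(OCc3ccccc3)c(I)c2
F5 | step 18 | 5-bromo-8-hydroxypinoresinol 5'-pinacolboronate | COc1cc([C@H]2OC[C@]3(O)[C@@H](c4cc(OC)c(O)c(B5OC(C)(C)C(C)(C)O5)c4)OC[C@H]23)cc(Br)c1O
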